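- At 15 min, the time of reading, this flask, a kinetic resolution, is judged by its remainder ratio: c(left-handed substrate) over c(right-handed substrate). The excess asked for is one minus this ratio over one plus it.

| setting | Saturday's | Sunday's | Thursday's | flask |
|---|---|---|---|---|
| left-handed substrate | 0.29 M | 0.29 M | 0.29 M | 0.29 M |
| right-handed substrate | 0.29 M | 0.29 M | 0.29 M | 0.29 M |
| solid reagent | 1.5 equiv | 6 equiv | 3 equiv | 3.00 equiv |
| free catalyst | 0.074 mol% | 0.074 mol% | 0.15 mol% | 0.074 mol% |
| impurity | 53 µM | 53 µM | 53 µM | 53 µM |
| remark | run made earlier | run made earlier | run made earlier |  |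
| time |  |  |  | 15 min |

| run | time / min | right-handed substrate / % | left-handed substrate / % | left-handed product / % |
|---|---|---|---|---|
| Saturday's | 2.50 | 50.3 | 44.8 | 4.4 |
| Saturday's | 5.00 | 49.5 | 38.0 | 11.7 |
| Saturday's | 8.00 | 49.1 | 30.3 | 19.8 |
| Saturday's | 10.0 | 48.6 | 25.1 | 25.0 |
| Saturday's | 12.0 | 47.8 | 20.0 | 29.6 |
| Saturday's | 15.0 | 46.7 | 13.1 | 36.4 |
| Sunday's | 1.00 | 49.6 | 48.9 | 0.9 |
| Sunday's | 3.00 | 49.4 | 43.0 | 5.2 |
| Sunday's | 5.00 | 49.8 | 38.6 | 12.0 |
| Sunday's | 8.00 | 48.8 | 29.9 | 20.3 |
| Sunday's | 12.0 | 48.5 | 19.7 | 29.8 |
| Sunday's | 15.0 | 46.9 | 13.4 | 36.8 |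
| Thursday's | 1.33 | 49.7 | 47.1 | 2.8 |
| Thursday's | 2.50 | 49.6 | 43.2 | 6.6 |
| Thursday's | 4.00 | 49.9 | 39.3 | 10.5 |
| Thursday's | 8.00 | 48.6 | 27.3 | 22.8 |
| Thursday's | 15.0 | 46.9 | 9.2 | 40.3 |

(readings scatter by 0.3 percentage points)

- free catalyst is single-handed; left-handed substrate and right-handed substrate are mirror images of each other, charged as a racemate, each of them at the stated concentration
- given per volume of solution although it is solid: solid reagent
- the numbers in the tables scatter by 0.3 percentage points (one standard deviation)
- steps that have been proposed: free catalyst + left-handed substrate <-> catalyst intermediate A; free catalyst + right-handed substrate <-> catalyst intermediate B; coupling partner + catalyst intermediate A -> free catalyst + left-handed product; coupling partner + catalyst intermediate B -> free catalyst + right-handed product; solid reagent <-> coupling partner; free catalyst + impurity -> spent catalyst A; 2 free catalyst -> spent catalyst B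
- at the start none of the solid reagent is in solution

1. whether the excess of right-handed substrate over left-handed substrate among what is left of the two reaches 95% by 15 min (yes / no)
2. the highest excess of right-handed substrate over left-handed substrate among what is left of the two up to 15 min

- Turned round, an excess of 95% needs an allowed ratio, one minus the excess over one plus it, of 0.0256.
- Saturday's run ends at a remainder ratio of 0.281, ten times the allowed ratio. With its c(right-handed substrate) of 46.7%, c(left-handed substrate) would have to be 1.20%, but it reads 13.1%.
- Thursday's run, with twice the flask's catalyst loading, still ends at 0.196, more than the allowed ratio.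
- Saturday's and Sunday's runs, at 1.5 equiv and 6 equiv of solid reagent, end within the scatter of each other. The flask lies between them in solid reagent and matches them in catalyst and impurity, so this reckoning puts it on their curves.
- Saturday's ratio falls from reading to reading, so this reckoning puts the flask's top at the end. The final readings of Saturday's and Sunday's runs together give an excess of 55.9%, less than the 95% wanted.
- The forecast gave no and a top of 56%, holding that “the solid amount does not matter”.
- The flask gives no and a top of 55.8%.

    free catalyst + left-handed substrate ⇌ catalyst intermediate A (K = 10.1 L mol⁻¹, k = 7970 L mol⁻¹ min⁻¹)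
    free catalyst + right-handed substrate ⇌ catalyst intermediate B (K = 1.10 L mol⁻¹, k = 17900 L mol⁻¹ min⁻¹)
    coupling partner + catalyst intermediate A → free catalyst + left-handed product (k = 8910 L mol⁻¹ min⁻¹)
    coupling partner + catalyst intermediate B → free catalyst + right-handed product (k = 2920 L mol⁻¹ min⁻¹)
    solid reagent ⇌ coupling partner, rate k5*(cs5 - [coupling partner]) while solid is left; crystals form when [coupling partner] > cs5 (solubility = 0.210 M, k = 0.0932 min⁻¹)
    free catalyst + impurity → spent catalyst A (k = 4.71 × 10⁵ L mol⁻¹ min⁻¹)
    2 free catalyst → spent catalyst B (k = 344 L mol⁻¹ min⁻¹)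

- At 7.31 min the flask makes coupling partner 1.05 times as fast as it uses it, and the step to left-handed product uses it 15 times as fast as the step to right-handed product. The flask's remainder ratio at 15.0 min is 0.284, ten times the allowed ratio. The neighbour charged with 2.1 × 10⁻⁴ M of impurity still holds, unbound, 90% of its charged left-handed substrate and 99.2% of its charged right-handed substrate, and its top of 4.70% corresponds to a remainder ratio of 0.910.

All runs were computed for an exercise; scatter was added.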